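**Retrosynthetic overview**

1. Chain numbering as in the target name: C1 (isobutenyl methyl) to C16 (benzylic CH2). The ketone carbon C5 is cut on both sides (C5–C6 and C4–C5) and becomes carbon monoxide.
2. Enabling feature: C5(=O) lies between the methyl-bearing sp2 carbon C6 of the (E)-C6=C7 alkene and the carbinol carbon C4 (an acyloin on an α-methyl enone). A 2-alkyne (C6≡C7 with the 6-methyl), CO and 3-methylbut-2-enal (C1–C4) can therefore be joined in one pot by hydrozirconation, CO insertion and acyl-anion addition.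
3. The 2-alkyne comes from (R)-linalool (C9–C16 and the C14 stereocentre). Its vinyl group is joined to an aryl bromide by B-alkyl Suzuki coupling; its (E)-methyl group is extended by SeO2 oxidation, bromination and propyne dianion/MeI (C6–C8).
4. End game: desilylation, then the p-methoxyphenol is converted to the hydroquinone with PhI(OAc)2 and dithionite.
5. Rings: none is formed. The benzene ring is bought with the first starting material and only passes through the quinone oxidation level in the last step.

Key step: step 8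

Remark: (R)-(−)-linalool is taken as the commercial natural enantiomer in high enantiomeric purity; its C3 becomes C14 of the target with no bond to the stereocentre broken.

**Route**

Step 1
Reactants: 1 4-methoxy-2-methylphenol
Product: 2 2-bromo-4-methoxy-6-methylphenol
Conditions: NBS (1.0 equiv), CH2Cl2, 0 °C
Reagents that add atoms: N-bromosuccinimide, O=C1CCC(=O)N1Br
Why: Electrophilic aromatic bromination goes ortho to the free phenol, the stronger donor, whose para position is blocked by OMe and whose other ortho position carries the methyl group.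

Step 2
Reactants: 2 2-bromo-4-methoxy-6-methylphenol
Product: 3 (2-bromo-4-methoxy-6-methylphenoxy)(tert-butyl)dimethylsilane
Conditions: TBSCl, imidazole, DMF, 40 °C
Reagents that add atoms: tert-butyldimethylsilyl chloride, CC(C)(C)[Si](C)(C)Cl
Why: Silyl ether formation on the phenol; the TBS ether of a 2,6-disubstituted phenol should withstand the later aqueous base, organolithium and zirconium hydride steps.

Step 3
Reactants: 4 (R)-linalool [(3R)-3,7-dimethylocta-1,6-dien-3-ol]
Product: 5 (3R)-3,7-dimethyl-3-(triethylsilyloxy)octa-1,6-diene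
Conditions: TESOTf, 2,6-lutidine, CH2Cl2, −78 → 0 °C
Reagents that add atoms: triethylsilyl trifluoromethanesulfonate, CC[Si](CC)(CC)OS(=O)(=O)C(F)(F)F
Why: Silyl triflate silylation of the tertiary alcohol forms only an O–Si bond, so the stereocentre is untouched.

Step 4
Reactants: 5 (3R)-3,7-dimethyl-3-(triethylsilyloxy)octa-1,6-diene; 3 (2-bromo-4-methoxy-6-methylphenoxy)(tert-butyl)dimethylsilane
Product: 7 tert-butyl{2-[(3R)-3,7-dimethyl-3-(triethylsilyloxy)oct-6-en-1-yl]-4-methoxy-6-methylphenoxy}dimethylsilane, via B-alkyl-9-BBN 6 (not isolated)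
Conditions: 9-BBN (0.5 M in THF), rt; then 3, Pd(OAc)2 (5 mol%), SPhos (10 mol%), K3PO4 (3 M aq), THF, 60 °C
Reagents that add atoms: none
Why: 9-BBN hydroborates only the monosubstituted alkene, at its terminal carbon, and the primary alkylborane is joined to the aryl bromide by B-alkyl Suzuki–Miyaura coupling; the stereocentre is not involved.

Step 5
Reactants: 7 tert-butyl{2-[(3R)-3,7-dimethyl-3-(triethylsilyloxy)oct-6-en-1-yl]-4-methoxy-6-methylphenoxy}dimethylsilane
Product: 8 (2E,6R)-8-[2-(tert-butyldimethylsilyloxy)-5-methoxy-3-methylphenyl]-2,6-dimethyl-6-(triethylsilyloxy)oct-2-en-1-ol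
Conditions: SeO2 (0.3 equiv), t-BuOOH (3 equiv), salicylic acid (0.1 equiv), CH2Cl2, 0 °C → rt
Reagents that add atoms: tert-butyl hydroperoxide, CC(C)(C)OO (oxygen atom relayed by catalytic SeO2)
Why: Catalytic SeO2 allylic oxidation (ene reaction, then [2,3]-sigmatropic shift) attacks the (E)-methyl group of a trisubstituted isopropylidene alkene and should give the (E)-allylic alcohol.

Step 6
Reactants: 8 (2E,6R)-8-[2-(tert-butyldimethylsilyloxy)-5-methoxy-3-methylphenyl]-2,6-dimethyl-6-(triethylsilyloxy)oct-2-en-1-ol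
Product: 9 tert-butyl{2-[(3R,6E)-8-bromo-3,7-dimethyl-3-(triethylsilyloxy)oct-6-en-1-yl]-4-methoxy-6-methylphenoxy}dimethylsilane
Conditions: CBr4, PPh3, CH2Cl2, −20 → 0 °C
Reagents that add atoms: carbon tetrabromide, BrC(Br)(Br)Br
Why: Appel bromination of the primary allylic alcohol proceeds by SN2 displacement at low temperature, without allylic shift or loss of the E geometry.

Step 7
Reactants: 9 tert-butyl{2-[(3R,6E)-8-bromo-3,7-dimethyl-3-(triethylsilyloxy)oct-6-en-1-yl]-4-methoxy-6-methylphenoxy}dimethylsilane; 10 propyne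
Product: 13 tert-butyl{2-[(3R,6E)-3,7-dimethyl-3-(triethylsilyloxy)dodec-6-en-10-yn-1-yl]-4-methoxy-6-methylphenoxy}dimethylsilane, via 1,3-dilithiopropyne 11 (not isolated), via lithium acetylide 12 (not isolated)
Conditions: 10 (3 equiv), n-BuLi (2 equiv per propyne), TMEDA, Et2O/hexane, −78 → 0 °C; 9, THF, −78 → −20 °C; then MeI, DMPU, −20 °C → rt
Reagents that add atoms: iodomethane, CI
Why: Sequential dialkylation of the propyne dianion: the more basic propargylic carbanion displaces the primary allylic bromide by SN2, and the remaining lithium acetylide is methylated in the same flask.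

Step 8
Reactants: 13 tert-butyl{2-[(3R,6E)-3,7-dimethyl-3-(triethylsilyloxy)dodec-6-en-10-yn-1-yl]-4-methoxy-6-methylphenoxy}dimethylsilane; 14 carbon monoxide; 15 3-methylbut-2-enal
Product: 18 (4S,6E,10E,14R)-16-[2-(tert-butyldimethylsilyloxy)-5-methoxy-3-methylphenyl]-4-hydroxy-2,6,10,14-tetramethyl-14-(triethylsilyloxy)hexadeca-2,6,10-trien-5-one, via alkenylzirconocene 16 (not isolated), via acylzirconocene 17 (not isolated)
Conditions: Cp2Zr(H)Cl (1.3 equiv), CH2Cl2, rt; CO (1 atm), rt; then 15 (3 equiv), B-butyl-N-tosyl-oxazaborolidinone from N-tosyl-(S)-tryptophan and BuB(OH)2 (30 mol%), EtCN/CH2Cl2, −78 → −40 °C; aq NaHCO3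
Reagents that add atoms: none
Why: Proposed new method: syn-hydrozirconation of the 2-alkyne gives both regioisomeric alkenylzirconocenes, which the small excess of Cp2Zr(H)Cl equilibrates to 16 with Zr on the less hindered, methyl-bearing carbon (H and Zr cis, which fixes the E geometry), CO then inserts into the C(sp2)–Zr bond with retention to form the C5–C6 bond in acylzirconocene 17, and this unmasked acyl anion adds through an open transition state to the aldehyde bound to the chiral boron Lewis acid, the zirconium taking the new alkoxide and freeing the boron. The closest known reactions are the hydrozirconation/CO insertion of alkynes to α,β-unsaturated acylzirconocene chlorides and their BF3·OEt2-promoted 1,2-addition to aldehydes and enals, which gives racemic α-ketols; what is new is the replacement of BF3 by the tryptophan-derived oxazaborolidinone, the Lewis acid of enantioselective Mukaiyama aldol additions to aldehydes, which have the same open geometry. No ring is closed. The only new stereocentre, C4, is set by the catalyst: the indole is expected to stack on the coordinated s-trans enal and cover its Si face, so that the acyl carbon adds to the Re face and gives the 4S alcohol, without influence from the remote C14 centre. The step needs regioselective hydrometalation (thermodynamic control at the methyl terminus of the 2-alkyne), chemoselectivity for the alkyne over the C10=C11 alkene (alkynes react much faster with Cp2Zr(H)Cl and nothing reducible is present), 1,2-addition (the β,β-disubstituted enal disfavours 1,4-attack) and the absence of a racemic background (acylzirconocene chlorides do not add to aldehydes without a Lewis acid).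

Step 9
Reactants: 18 (4S,6E,10E,14R)-16-[2-(tert-butyldimethylsilyloxy)-5-methoxy-3-methylphenyl]-4-hydroxy-2,6,10,14-tetramethyl-14-(triethylsilyloxy)hexadeca-2,6,10-trien-5-one
Product: 19 (4S,6E,10E,14R)-4,14-dihydroxy-16-(2-hydroxy-5-methoxy-3-methylphenyl)-2,6,10,14-tetramethylhexadeca-2,6,10-trien-5-one
Conditions: TBAF, AcOH (1:1), THF, 0 °C → rt
Reagents that add atoms: none
Why: Fluoride-mediated desilylation, buffered with acetic acid, should remove the aryl TBS and tertiary TES ethers without enolizing the α-ketol; no stereocentre is touched.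

Step 10
Reactants: 19 (4S,6E,10E,14R)-4,14-dihydroxy-16-(2-hydroxy-5-methoxy-3-methylphenyl)-2,6,10,14-tetramethylhexadeca-2,6,10-trien-5-one
Product: 21 (4S,6E,10E,14R)-16-(2,5-dihydroxy-3-methylphenyl)-4,14-dihydroxy-2,6,10,14-tetramethylhexadeca-2,6,10-trien-5-one (CNP0172251.1), via quinone 20 (not isolated)
Conditions: PhI(OAc)2 (1.1 equiv), MeCN/H2O, 0 °C; then aq Na2S2O4, EtOAc, argon
Reagents that add atoms: water, O
Why: Hypervalent-iodine oxidation of a p-methoxyphenol (water adds at the para carbon, methanol is lost) gives the p-benzoquinone, which dithionite reduces at once to the hydroquinone; alkenes, alcohols and the ketol are not expected to react at 0 °C.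

**Compound list**

1 | 4-methoxy-2-methylphenol | COc1ccc(O)c(C)c1 | starting material
2 | 2-bromo-4-methoxy-6-methylphenol | COc1cc(C)c(O)c(Br)c1 | intermediate
3 | (2-bromo-4-methoxy-6-methylphenoxy)(tert-butyl)dimethylsilane | COc1cc(C)c(O[Si](C)(C)C(C)(C)C)c(Br)c1 | intermediate
4 | (R)-linalool, (3R)-3,7-dimethylocta-1,6-dien-3-ol | CC(C)=CCC[C@@](C)(O)C=C | starting material
5 | (3R)-3,7-dimethyl-3-(triethylsilyloxy)octa-1,6-diene | CC(C)=CCC[C@@](C)(O[Si](CC)(CC)CC)C=C | intermediate
6 | B-alkyl-9-BBN from terminal hydroboration of 5 (not isolated) | CC(C)=CCC[C@@](C)(O[Si](CC)(CC)CC)CCB1C2CCCC1CCC2 | intermediate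
7 | tert-butyl{2-[(3R)-3,7-dimethyl-3-(triethylsilyloxy)oct-6-en-1-yl]-4-methoxy-6-methylphenoxy}dimethylsilane | CC(C)=CCC[C@@](C)(O[Si](CC)(CC)CC)CCc1cc(OC)cc(C)c1O[Si](C)(C)C(C)(C)C | intermediate
8 | (2E,6R)-8-[2-(tert-butyldimethylsilyloxy)-5-methoxy-3-methylphenyl]-2,6-dimethyl-6-(triethylsilyloxy)oct-2-en-1-ol | OC/C(C)=C/CC[C@@](C)(O[Si](CC)(CC)CC)CCc1cc(OC)cc(C)c1O[Si](C)(C)C(C)(C)C | intermediate
9 | tert-butyl{2-[(3R,6E)-8-bromo-3,7-dimethyl-3-(triethylsilyloxy)oct-6-en-1-yl]-4-methoxy-6-methylphenoxy}dimethylsilane | BrC/C(C)=C/CC[C@@](C)(O[Si](CC)(CC)CC)CCc1cc(OC)cc(C)c1O[Si](C)(C)C(C)(C)C | intermediate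
10 | propyne | CC#C | starting material
11 | 1,3-dilithiopropyne (not isolated) | [Li]CC#C[Li] | intermediate
12 | lithium acetylide from alkylation of 11 by 9 (not isolated) | [Li]C#CCC/C(C)=C/CC[C@@](C)(O[Si](CC)(CC)CC)CCc1cc(OC)cc(C)c1O[Si](C)(C)C(C)(C)C | intermediate
13 | tert-butyl{2-[(3R,6E)-3,7-dimethyl-3-(triethylsilyloxy)dodec-6-en-10-yn-1-yl]-4-methoxy-6-methylphenoxy}dimethylsilane | CC#CCC/C(C)=C/CC[C@@](C)(O[Si](CC)(CC)CC)CCc1cc(OC)cc(C)c1O[Si](C)(C)C(C)(C)C | intermediate
14 | carbon monoxide | [C-]#[O+] | starting material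
15 | 3-methylbut-2-enal | CC(C)=CC=O | starting material
16 | (E)-alkenylzirconocene chloride, Zr on the methyl-bearing carbon, Cp drawn σ-bonded (not isolated) | Cl[Zr](C1C=CC=C1)(C1C=CC=C1)/C(C)=C/CC/C(C)=C/CC[C@@](C)(O[Si](CC)(CC)CC)CCc1cc(OC)cc(C)c1O[Si](C)(C)C(C)(C)C | intermediate
17 | α,β-unsaturated acylzirconocene chloride, Cp drawn σ-bonded (not isolated) | Cl[Zr](C1C=CC=C1)(C1C=CC=C1)C(=O)/C(C)=C/CC/C(C)=C/CC[C@@](C)(O[Si](CC)(CC)CC)CCc1cc(OC)cc(C)c1O[Si](C)(C)C(C)(C)C | intermediate
18 | (4S,6E,10E,14R)-16-[2-(tert-butyldimethylsilyloxy)-5-methoxy-3-methylphenyl]-4-hydroxy-2,6,10,14-tetramethyl-14-(triethylsilyloxy)hexadeca-2,6,10-trien-5-one | CC(C)=C[C@H](O)C(=O)/C(C)=C/CC/C(C)=C/CC[C@@](C)(O[Si](CC)(CC)CC)CCc1cc(OC)cc(C)c1O[Si](C)(C)C(C)(C)C | intermediate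
19 | (4S,6E,10E,14R)-4,14-dihydroxy-16-(2-hydroxy-5-methoxy-3-methylphenyl)-2,6,10,14-tetramethylhexadeca-2,6,10-trien-5-one | CC(C)=C[C@H](O)C(=O)/C(C)=C/CC/C(C)=C/CC[C@@](C)(O)CCc1cc(OC)cc(C)c1O | intermediate
20 | 2-[(3R,6E,10E,13S)-3,13-dihydroxy-3,7,11,15-tetramethyl-12-oxohexadeca-6,10,14-trien-1-yl]-6-methyl-1,4-benzoquinone (not isolated) | CC(C)=C[C@H](O)C(=O)/C(C)=C/CC/C(C)=C/CC[C@@](C)(O)CCC1=CC(=O)C=C(C)C1=O | intermediate
21 | (4S,6E,10E,14R)-16-(2,5-dihydroxy-3-methylphenyl)-4,14-dihydroxy-2,6,10,14-tetramethylhexadeca-2,6,10-trien-5-one, CNP0172251.1 | CC(C)=C[C@H](O)C(=O)/C(C)=C/CC/C(C)=C/CC[C@@](C)(O)CCc1cc(O)cc(C)c1O | target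

**Step count**

Total: 10 steps. Longest linear sequence: 9 steps (from 1: steps 1, 2 and 4–10); the linalool branch joins at step 4.

**Steps most likely to fail**

Step 8 (proposed new method). Facial discrimination in the acyl transfer may be poor, because the transition state is open and a zirconium-promoted racemic pathway could compete. Regio-equilibration of the hydrozirconation may also be incomplete. Either would give C4 epimers or regioisomers that are hard to separate, since the second stereocentre is remote. The fallback sets out from 13 and returns at 19, using known chemistry only. Hydrozirconation of 13 under thermodynamic control (Cp2Zr(H)Cl, THF, 45 °C) and iodinolysis (I2) should give the (E)-vinyl iodide F1. Separately, (R)-2,3-O-isopropylideneglyceraldehyde and isopropylidenetriphenylphosphorane (from isopropyltriphenylphosphonium iodide and n-BuLi) should give the (S)-dioxolane F2. Aqueous acetic acid frees the (S)-diol F3, TESCl/imidazole gives the bis-TES ether F4, and Swern oxidation, which converts the primary TES ether selectively, gives the (S)-aldehyde F5. Nozaki–Hiyama–Kishi coupling of F1 with F5 (CrCl2, NiCl2 cat., DMSO) forms the same C5–C6 bond and should give the allylic alcohol F6 as a mixture of C5 epimers. Dess–Martin oxidation converges both epimers on the silyl-protected ketol F7, and TBAF/AcOH then removes all three silyl groups to give 19. In this sequence the C4 configuration comes from the chiral pool.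

Step 5. Conversion may stall, the product may over-oxidize to the enal, and the allylic CH2 may be oxidized in competition, all of which erode the yield of the (E)-alcohol. The fallback sets out from 7 and returns at 8. Oxidative cleavage of the isopropylidene alkene of 7 (OsO4 cat., NaIO4, 2,6-lutidine, dioxane/H2O) should give the aldehyde F8. E-selective Wittig olefination with ethyl 2-(triphenylphosphoranylidene)propanoate should give the (E)-enoate F9, and DIBAL-H reduction (CH2Cl2, −78 °C) gives 8. The allylic oxidation is thus replaced by cleavage and rebuilding of the trisubstituted alkene.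

Step 7. The propyne dianion is ambident and may react through its allenyl form. SN2′ attack or halogen–metal exchange on the allylic bromide, and incomplete methylation of the acetylide, may also occur. The fallback sets out from 9 and returns at 13. The monoanion of 1-(trimethylsilyl)propyne (n-BuLi, THF, −78 °C), which alkylates only at its propargylic carbon, should convert 9 into the silylalkyne F10. Silver-catalysed protiodesilylation (AgNO3 cat., acetone/H2O), which spares the aryl silyl ether, gives the terminal alkyne F11. Deprotonation (n-BuLi, THF, −78 °C) and methylation with MeI give 13.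

Further compounds
F1 | step 8 | tert-butyl{2-[(3R,6E,10E)-11-iodo-3,7-dimethyl-3-(triethylsilyloxy)dodeca-6,10-dien-1-yl]-4-methoxy-6-methylphenoxy}dimethylsilane | I/C(C)=C/CC/C(C)=C/CC[C@@](C)(O[Si](CC)(CC)CC)CCc1cc(OC)cc(C)c1O[Si](C)(C)C(C)(C)C
F2 | step 8 | (S)-2,2-dimethyl-4-(2-methylprop-1-en-1-yl)-1,3-dioxolane | CC(C)=C[C@H]1COC(C)(C)O1
F3 | step 8 | (S)-4-methylpent-3-ene-1,2-diol | CC(C)=C[C@H](O)CO
F4 | step 8 | (S)-4-methyl-1,2-bis(triethylsilyloxy)pent-3-ene | CC(C)=C[C@H](O[Si](CC)(CC)CC)CO[Si](CC)(CC)CC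
F5 | step 8 | (S)-4-methyl-2-(triethylsilyloxy)pent-3-enal | CC(C)=C[C@H](O[Si](CC)(CC)CC)C=O
F6 | step 8 | (4S,6E,10E,14R)-16-[2-(tert-butyldimethylsilyloxy)-5-methoxy-3-methylphenyl]-2,6,10,14-tetramethyl-4,14-bis(triethylsilyloxy)hexadeca-2,6,10-trien-5-ol, both C5 epimers | CC(C)=C[C@H](O[Si](CC)(CC)CC)C(O)/C(C)=C/CC/C(C)=C/CC[C@@](C)(O[Si](CC)(CC)CC)CCc1cc(OC)cc(C)c1O[Si](C)(C)C(C)(C)C
F7 | step 8 | (4S,6E,10E,14R)-16-[2-(tert-butyldimethylsilyloxy)-5-methoxy-3-methylphenyl]-2,6,10,14-tetramethyl-4,14-bis(triethylsilyloxy)hexadeca-2,6,10-trien-5-one | CC(C)=C[C@H](O[Si](CC)(CC)CC)C(=O)/C(C)=C/CC/C(C)=C/CC[C@@](C)(O[Si](CC)(CC)CC)CCc1cc(OC)cc(C)c1O[Si](C)(C)C(C)(C)C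
F8 | step 5 | (4S)-6-[2-(tert-butyldimethylsilyloxy)-5-methoxy-3-methylphenyl]-4-methyl-4-(triethylsilyloxy)hexanal | O=CCC[C@@](C)(O[Si](CC)(CC)CC)CCc1cc(OC)cc(C)c1O[Si](C)(C)C(C)(C)C
F9 | step 5 | ethyl (2E,6R)-8-[2-(tert-butyldimethylsilyloxy)-5-methoxy-3-methylphenyl]-2,6-dimethyl-6-(triethylsilyloxy)oct-2-enoate | CCOC(=O)/C(C)=C/CC[C@@](C)(O[Si](CC)(CC)CC)CCc1cc(OC)cc(C)c1O[Si](C)(C)C(C)(C)C
F10 | step 7 | tert-butyl{2-[(3R,6E)-3,7-dimethyl-3-(triethylsilyloxy)-11-(trimethylsilyl)undec-6-en-10-yn-1-yl]-4-methoxy-6-methylphenoxy}dimethylsilane | C[Si](C)(C)C#CCC/C(C)=C/CC[C@@](C)(O[Si](CC)(CC)CC)CCc1cc(OC)cc(C)c1O[Si](C)(C)C(C)(C)C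
F11 | step 7 | tert-butyl{2-[(3R,6E)-3,7-dimethyl-3-(triethylsilyloxy)undec-6-en-10-yn-1-yl]-4-methoxy-6-methylphenoxy}dimethylsilane | C#CCC/C(C)=C/CC[C@@](C)(O[Si](CC)(CC)CC)CCc1cc(OC)cc(C)c1O[Si](C)(C)C(C)(C)C
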